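The oak flask stood closed and stirred at constant temperature when I handed it over, and this note tells you what I expected in it.

| flask | starting material | coupling partner | protic impurity | free catalyst | remark |
|---|---|---|---|---|---|
| oak | 0.050 M | 1.1 equiv | 0.010 M | 1.4 mol% | the very flask that is asked about, followed so far |
| birch | 0.050 M | 1.7 equiv | 0.010 M | 1.4 mol% | run made earlier |
| flask | 0.050 M | 1.10 equiv | 0.0100 M | 1.4 mol% |  |

- oak (time / h: target / %, starting material / %): 0.200: 14, 71; 0.333: 21, 62; 0.500: 26, 56; 0.833: 28, 52; 1.33: 29, 49; 2.50: 36, 46
- birch (time / h: target / %, starting material / %): 0.200: 14, 73; 0.333: 19, 61; 0.500: 28, 58; 0.833: 30, 48; 1.33: 36, 44; 2.50: 40, 43

(each reading ± 2 percentage points)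

- apparent order in free catalyst when 20 % of the starting material are converted (percent change of the rate of making target for one percent more free catalyst charged)
- apparent order in coupling partner when 20 % of the starting material are converted (percent change of the rate of making target for one percent more coupling partner charged)
- factor on the rate of making target when 20 % of the starting material are converted if coupling partner is charged twice over

- no earlier run changes the charge of free catalyst; that part of a forecast is a guess

Starting material is the limiting reagent on paper, since coupling partner went in at 1.10 equiv. I wrote its balance: what is left, plus target, plus what the protic impurity took, equals what was charged, apart from what sits on the catalyst, which I took as at most 1.4 mol% of the charge. Assuming that each impurity took one starting material: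

open share = one minus c(protic impurity) / c(starting material), as charged

open share = one minus 0.0100 M / 0.050 M = 80.0 %

That is the open share, the part of the charge that the impurity leaves for coupling. At 2.50 h, starting material and target in oak summed to 82.0 %. In birch, with the same impurity charge, they summed to 83.0 %, each reading being good to 2 percentage points. I therefore expected that sum to stay near the open share when you came. I asked you to leave the catalyst charge alone, as neither run changed it and its effect was a guess.

The forecast gave orders of 0.9 in free catalyst and 0.12 in coupling partner, and a factor of 1.08 on doubling the partner, noting that “Early target formation is the same within noise”.

The flask gave 1.1, 0.33 and 1.19, so the partner order was higher than forecast, while the factor fell within its margin.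

    coupling partner + free catalyst → catalyst intermediate A (k = 63.8 /M/min)
    starting material + catalyst intermediate A → catalyst intermediate B (k = 88.7 /M/min)
    catalyst intermediate B → catalyst intermediate C (k = 5.63 /min)
    catalyst intermediate C ⇌ free catalyst + target (K = 0.0570 M, k = 4.48 /min)
    2 coupling partner → self-condensation product (k = 1.30 /M/min)
    starting material + protic impurity → quenched substrate (k = 2.42 /M/min)

At 6.00 h, starting material and target in the flask summed to 79.7 %, against the open share of 80.0 %, with quenched substrate at 20.0 % and coupling partner at 0 % of its charge. At the start, self-condensation used coupling partner 3.2 times as fast as its binding to free catalyst did. By 0.600 h, the flask held 0.0186 M of self-condensation product and 8.97 % of its coupling partner charge.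

The numbers in the tables stem from a simulated flask for substances that don't exist, and the scatter is random.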